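## The problem

Target 34 is a single ten-membered carbocycle with no second ring to template it, so the ring has to be closed against medium-ring strain. The ring is numbered C1(CH3)=C2H, C3H(OH), C4H(i-Pr), C5H(O-aroyl), C6H2, C7(CH3)=C8H, C9H2, C10H2. Both trisubstituted alkenes are Z and together form a 1,5-diene. The three stereocentres are contiguous and all S, with C4/C5 syn and C3/C5 anti in the extended chain. This is the pattern of a syn aldol followed by a hydroxyl-directed 1,3-anti reduction: an auxiliary can set C4 and C5, and the C5 oxygen can then control C3. The two oxygens end differently, a free allylic alcohol at C3 and a 4-hydroxybenzoate at C5, so they must be told apart and the ester must not migrate to C3. The aryl ester and the phenol will not survive carbanions or hydride. The C3 allylic alcohol and the (Z,Z)-1,5-diene are sensitive to strong acid and heat, and neither Z alkene may be equilibrated. The feature that opens the key step is the C9–C10 bond: both carbons are allylic methylenes (to C7=C8 and to C1=C2), neither is a stereocentre, and a sulfone on C9 lets them be joined as carbanion and allylic chloride.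

## Retrosynthesis

**Ester last (34 ⇒ 33 ⇒ 28 + 31).** The C5–O acyl bond is cut first. The 4-hydroxybenzoate cannot pass through a carbanion cyclisation or a hydride desulfonylation, so it is attached to ring alcohol 28 as the silyl-protected acid 31, made in one step from 4-hydroxybenzoic acid 29. The forward steps must acylate a hindered ring alcohol and then remove two silyl groups without moving the ester to C3.

**Traceless activator (28 ⇒ 26).** The C9–H bond is traced back to a C9 phenyl sulfone and the C5 hydroxyl to a pivalate. One hydride reagent should remove both, so macrocycle 26 needs no separate deprotection step.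

**Ring closure (26 ⇒ 24, C9–C10).** Cutting C2–C3, C3–C4 or C4–C5 would make a stereocentre during a medium-ring closure, where acyclic models are unreliable. The C9–C10 cut creates no lasting stereocentre and touches neither alkene. The precursor 24 is an open chain with all three stereocentres and both Z alkenes already in place. The forward reaction must be an intramolecular SN2 alkylation of a sulfonyl allyl anion at a primary allylic chloride, under dilution, at the α-carbon.

**End groups (24 ⇒ 22 ⇒ 21 ⇒ 19 ⇒ 18).** The sulfone must be installed before the chloride, since sulfinate would displace either allylic leaving group. C9 and C10 are therefore carried as two differently masked primary alcohols: a primary TBS ether at C9 and a PMB ether at C10. The C3 oxygen carries a hindered secondary TBS ether and the C5 oxygen a pivalate. The pivalate has no α-hydrogen and a shielded carbonyl, and it is cleaved by the hydride of the desulfonylation step.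

**C3 and the differentiation of the two oxygens (18 ⇒ 17 ⇒ 16).** A borohydride anti-reduction of β-hydroxy enone 16 would give a diol with two similar secondary hydroxyls. An Evans–Tishchenko reduction with pivalaldehyde sets C3 anti to C5 and leaves the acyl group on the C5 oxygen. The stereocentre and the differentiation therefore come from one step, and the acyl group lands on the oxygen that carries the ester in the target.

**C2–C3 (16 ⇒ 10 + 14).** The enone is cut at the ketone into Weinreb amide 10 and a Z-alkenyllithium 15 made from iodide 14. Addition to an aldehyde instead would create C3 without control. Iodide 14 comes in two steps from propargyl alcohol 11 through Z-iodo alcohol 13, whose geometry is fixed by a chelated carbomagnesiation.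

**C4–C5 (10 ⇒ 9 ⇒ 7 + 6).** An Evans syn aldol between the commercially available (R)-isovaleryl oxazolidinone 7 and β,γ-unsaturated aldehyde 6 sets both centres. The aldehyde must be used without isomerisation into conjugation.

**The Z C5–C9 unit (6 ⇒ 5 ⇒ 3 ⇒ 2 ⇒ 1).** Reduction of a lactone to a Z-diol would give two primary hydroxyls that are hard to distinguish. (Z)-3-Methylpent-2-en-4-yn-1-ol 1 already has the Z trisubstituted alkene and two different termini, an alcohol (C9) and an alkyne (C6, C5). Silylation, semi-hydrogenation, terminal hydroboration and oxidation convert it into 6.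

## Roads not taken

**Alternative 1:** The ring is cut at C4–C5. Open-chain bromo aldehyde A1 is treated with CrCl2; the allylchromium species adds through C4 to the C5 aldehyde and gives ten-membered alcohol A2, with an isopropenyl group at C4.
- Merits: ring closure and two stereocentres come from one step, and the anti preference of allylchromium additions corresponds to the C4/C5 relationship needed. The C5 hydroxyl emerges free beside a protected C3 oxygen, so the two oxygens are differentiated automatically. In this respect it is better than the chosen plan, which spends an Evans–Tishchenko step and an ester cleavage on it.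
- Weak points: the configuration of C4 relative to C3 must come from a ten-membered transition state with no dependable model. The isopropenyl group must then be hydrogenated in the presence of two trisubstituted ring alkenes. A1 combines a β,γ-unsaturated aldehyde with an allylic bromide in one molecule.
- Comparison: the chosen plan sets all three centres in the open chain with reagent and substrate control, and its ring closure creates no lasting stereocentre.

**Alternative 2:** The ring is cut at C3–C4 through a ring contraction. Tin–lithium exchange in thirteen-membered cyclic ether A3 gives an α-alkoxyallyllithium, and 2,3-Wittig rearrangement gives ten-membered alcohol A4.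
- Merits: a thirteen-membered ether should close more easily than a ten-membered carbocycle. The sigmatropic step forms C3–C4 with both stereocentres and leaves C3 as a free hydroxyl beside a C5 PMB ether.
- Weak points: A3 needs a configurationally defined α-alkoxystannane inside a macrocyclic ether, which is a long preparation. The C3/C4 outcome depends on a transannular transition state. A 1,2-shift can compete. The isopropenyl group must be reduced selectively, as in alternative 1. Tin is used stoichiometrically.
- Comparison: this road is better on the entropy of ring closure. The chosen plan answers with dilution and a chain pre-folded by two Z alkenes, and it has a shorter, stereochemically secure precursor.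

**Alternative 3:** The ring is cut at C2–C3 with the ester already in place. Z-alkenyl iodide aldehyde A5 is closed with CrCl2 and catalytic NiCl2 to give the O-silylated target A6.
- Merits: only one desilylation follows the ring closure, so in step count after cyclisation this road is clearly better than the chosen one. The chromium conditions tolerate the ester and keep the alkene geometry.
- Weak points: C3 is created in the ring-closing event and must come out 3,4-anti and 3,5-anti, with nothing reliable to enforce it. A5 is an α-branched β-acyloxy aldehyde, open to epimerisation at C4 and to β-elimination of the carboxylate. A wrong C3 epimer would have to be corrected beside a migration-prone ester.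
- Comparison: the chosen plan accepts four steps after cyclisation in exchange for a robust precursor and a C3 centre fixed before the ring exists.

Key step: step 16

Assumptions: (Z)-3-methylpent-2-en-4-yn-1-ol 1 is taken as the commercially available single geometric isomer. Macrocyclic sulfone 26 is carried on as a mixture of C9 epimers, so its SMILES leaves that carbon without a descriptor. Macrocycle names use IUPAC ring locants, in which C1 is the ester carbon (C5 of the strategic numbering above).

## Route

Step 1
Reactants: 1 (Z)-3-methylpent-2-en-4-yn-1-ol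
Product: 2 tert-butyldimethyl{[(2Z)-3-methylpent-2-en-4-yn-1-yl]oxy}silane
Conditions: TBSCl, imidazole, CH2Cl2, 0 °C → rt
Reagents that add atoms: tert-butyldimethylsilyl chloride, CC(C)(C)[Si](C)(C)Cl
Why: Imidazole-mediated silylation of a primary allylic alcohol; the Z enyne is not touched.

Step 2
Reactants: 2 silyl enyne
Product: 3 tert-butyldimethyl{[(2Z)-3-methylpenta-2,4-dien-1-yl]oxy}silane
Conditions: H2 (1 atm), Pd/CaCO3 poisoned with Pb(OAc)2 (Lindlar catalyst), quinoline, hexane, rt, stopped after one equivalent of H2
Reagents that add atoms: none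
Why: Lindlar semi-hydrogenation stops a terminal alkyne at the vinyl stage; the trisubstituted alkene is not reduced on the poisoned catalyst, so the Z geometry of 1 is kept.

Step 3
Reactants: 3 silyl diene
Product: 5 (3Z)-5-[(tert-butyldimethylsilyl)oxy]-3-methylpent-3-en-1-ol, via B-alkyl-9-BBN adduct 4 (not isolated)
Conditions: 9-BBN, THF, 0 °C → rt; then NaOH (aq), H2O2, 0 °C
Reagents that add atoms: hydrogen peroxide, OO
Why: Hydroboration–oxidation; 9-BBN adds only to the monosubstituted vinyl group with boron on the terminal carbon, and oxidation gives the homoallylic alcohol with the trisubstituted Z alkene intact.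

Step 4
Reactants: 5 homoallylic alcohol
Product: 6 (3Z)-5-[(tert-butyldimethylsilyl)oxy]-3-methylpent-3-enal
Conditions: Dess–Martin periodinane, NaHCO3, CH2Cl2, 0 °C → rt; crude aldehyde used at once
Reagents that add atoms: none
Why: Dess–Martin oxidation under buffered, base-free conditions should give the β,γ-unsaturated aldehyde without moving the alkene into conjugation.

Step 5
Reactants: 7 (4R)-4-benzyl-3-(3-methylbutanoyl)-1,3-oxazolidin-2-one; 6 aldehyde
Product: 9 (4R)-4-benzyl-3-[(2R,3S,5Z)-7-[(tert-butyldimethylsilyl)oxy]-3-hydroxy-5-methyl-2-(propan-2-yl)hept-5-enoyl]-1,3-oxazolidin-2-one, via dibutylboron Z-enolate 8 (not isolated)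
Conditions: 7, n-Bu2BOTf, Et3N, CH2Cl2, −78 → 0 °C; 6, −78 → 0 °C; pH 7 buffer, MeOH, H2O2, 0 °C
Reagents that add atoms: none
Why: Evans syn aldol reaction: the boron Z-enolate reacts through a Zimmerman–Traxler chair on the face away from the benzyl group of the (R)-auxiliary, which sets C4 and C5 syn with the required absolute configuration. The aldehyde meets only the preformed enolate at low temperature, so it is not exposed to free amine.

Step 6
Reactants: 9 aldol adduct
Product: 10 (2R,3S,5Z)-7-[(tert-butyldimethylsilyl)oxy]-3-hydroxy-N-methoxy-N,5-dimethyl-2-(propan-2-yl)hept-5-enamide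
Conditions: MeNHOMe·HCl, AlMe3, CH2Cl2, −20 → 0 °C; KNaC4H4O6 (aq)
Reagents that add atoms: N,O-dimethylhydroxylamine hydrochloride, CNOC.Cl
Why: Aluminium amide transamination of an aldol adduct to the Weinreb amide; the aluminium alkoxide of the free C5 hydroxyl delivers the nucleophile to the exocyclic carbonyl, which should keep it away from the ring carbonyl despite the α-isopropyl group.

Step 7
Reactants: 11 propargyl alcohol
Product: 13 (2Z)-3-iodo-2-methylprop-2-en-1-ol, via cyclic alkenylmagnesium alkoxide 12 (not isolated)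
Conditions: MeMgBr (2.2 equiv), CuI (10 mol%), THF, −10 °C → rt; then I2, −78 → 0 °C
Reagents that add atoms: methylmagnesium bromide, C[Mg]Br; iodine, II
Why: Copper-catalysed anti carbomagnesiation of a propargylic alkoxide (Duboudin reaction): methyl adds to C2 and magnesium to C3 within a five-membered chelate, so iodinolysis places iodine cis to the CH2OH group.

Step 8
Reactants: 13 Z-iodo alcohol
Product: 14 1-({[(2Z)-3-iodo-2-methylprop-2-en-1-yl]oxy}methyl)-4-methoxybenzene
Conditions: NaH, 4-methoxybenzyl chloride, n-Bu4NI (cat.), THF/DMF, 0 °C → rt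
Reagents that add atoms: 4-methoxybenzyl chloride, COc1ccc(CCl)cc1
Why: Williamson etherification; an ether is chosen over a silyl ether because a silyl group cis to the later carbon–lithium bond would invite 1,4 oxygen-to-carbon silyl migration.

Step 9
Reactants: 10 Weinreb amide; 14 Z-alkenyl iodide
Product: 16 (2Z,5R,6S,8Z)-10-[(tert-butyldimethylsilyl)oxy]-6-hydroxy-1-[(4-methoxyphenyl)methoxy]-2,8-dimethyl-5-(propan-2-yl)deca-2,8-dien-4-one, via Z-alkenyllithium 15 (not isolated)
Conditions: 14, t-BuLi (2 equiv), Et2O, −78 °C; 10, i-PrMgCl (1 equiv), THF, −40 °C; mixed at −78 → −30 °C; NH4Cl (aq)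
Reagents that add atoms: none
Why: Lithium–iodine exchange with retention of alkene geometry, then ketone synthesis from the Weinreb amide, whose chelated tetrahedral adduct prevents over-addition. The C5 hydroxyl is first turned into its magnesium alkoxide so that no alkenyllithium is spent as a base.

Step 10
Reactants: 16 β-hydroxy enone
Product: 17 (2Z,4S,5S,6S,8Z)-10-[(tert-butyldimethylsilyl)oxy]-4-hydroxy-1-[(4-methoxyphenyl)methoxy]-2,8-dimethyl-5-(propan-2-yl)deca-2,8-dien-6-yl 2,2-dimethylpropanoate
Conditions: SmI2 (0.3 equiv), t-BuCHO (6 equiv), THF, −10 °C, dark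
Reagents that add atoms: pivalaldehyde, CC(C)(C)C=O
Why: Evans–Tishchenko reduction: the samarium-bound hemiacetal of the C5 hydroxyl and pivalaldehyde delivers hydride intramolecularly to the C3 ketone through a chair-like bicyclic transition state, which gives the 1,3-anti relationship and hence the required C3 configuration. The acyl group stays on the C5 oxygen, so the two hydroxyls are differentiated in the same step, and the hindered enone is reduced only at the carbonyl.

Step 11
Reactants: 17 hydroxy pivalate
Product: 18 (2Z,4S,5R,6S,8Z)-4,10-bis[(tert-butyldimethylsilyl)oxy]-1-[(4-methoxyphenyl)methoxy]-2,8-dimethyl-5-(propan-2-yl)deca-2,8-dien-6-yl 2,2-dimethylpropanoate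
Conditions: TBSOTf, 2,6-lutidine, CH2Cl2, −78 → 0 °C
Reagents that add atoms: tert-butyldimethylsilyl trifluoromethanesulfonate, CC(C)(C)[Si](C)(C)OS(=O)(=O)C(F)(F)F
Why: Silylation of a hindered secondary allylic alcohol with a silyl triflate and a non-nucleophilic base; the low temperature gives the pivalate no chance to migrate (the C5 descriptor changes by priority only).

Step 12
Reactants: 18 bis-silyl ether
Product: 19 (2Z,4S,5R,6S,8Z)-4-[(tert-butyldimethylsilyl)oxy]-10-hydroxy-1-[(4-methoxyphenyl)methoxy]-2,8-dimethyl-5-(propan-2-yl)deca-2,8-dien-6-yl 2,2-dimethylpropanoate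
Conditions: HF·pyridine, pyridine, THF, 0 °C
Reagents that add atoms: none
Why: Selective desilylation: the primary allylic silyl ether is cleaved by buffered HF·pyridine well before the secondary one, which is flanked by the alkene and the isopropyl-bearing carbon. Ester and PMB ether are inert.

Step 13
Reactants: 19 C9 alcohol (chain C10)
Product: 21 (2Z,4S,5R,6S,8Z)-10-(benzenesulfonyl)-4-[(tert-butyldimethylsilyl)oxy]-1-[(4-methoxyphenyl)methoxy]-2,8-dimethyl-5-(propan-2-yl)deca-2,8-dien-6-yl 2,2-dimethylpropanoate, via C9 allylic mesylate 20 (not isolated)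
Conditions: MsCl, Et3N, CH2Cl2, −20 °C; then PhSO2Na, n-Bu4NI (cat.), DMF, 0 °C → rt
Reagents that add atoms: sodium benzenesulfinate, [Na+].[O-]S(=O)c1ccccc1
Why: Mesylation, then SN2 displacement by sulfinate through sulfur at a primary allylic carbon; direct substitution keeps the position and Z geometry of the alkene.

Step 14
Reactants: 21 sulfone PMB ether
Product: 22 (2Z,4S,5R,6S,8Z)-10-(benzenesulfonyl)-4-[(tert-butyldimethylsilyl)oxy]-1-hydroxy-2,8-dimethyl-5-(propan-2-yl)deca-2,8-dien-6-yl 2,2-dimethylpropanoate
Conditions: DDQ, CH2Cl2/pH 7 buffer, 0 °C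
Reagents that add atoms: none
Why: Oxidative cleavage of the PMB ether by DDQ through hydride abstraction at the electron-rich benzylic carbon; sulfone, pivalate, silyl ether and the isolated alkenes are not oxidised under buffered conditions.

Step 15
Reactants: 22 C10 alcohol (chain C1)
Product: 24 (2Z,4S,5R,6S,8Z)-10-(benzenesulfonyl)-4-[(tert-butyldimethylsilyl)oxy]-1-chloro-2,8-dimethyl-5-(propan-2-yl)deca-2,8-dien-6-yl 2,2-dimethylpropanoate, via C10 allylic mesylate 23 (not isolated)
Conditions: MsCl, LiCl, 2,4,6-collidine, DMF, 0 °C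
Reagents that add atoms: lithium chloride, [Li+].[Cl-]
Why: Collington–Meyers chlorination: the mesylate is displaced by chloride at the primary allylic carbon without transposition or loss of Z geometry, and collidine is too weak a base to deprotonate the sulfone.

Step 16
Reactants: 24 open-chain (Z,Z) allylic chloride phenyl sulfone
Product: 26 (1S,3Z,7Z,9S,10R)-5-(benzenesulfonyl)-9-[(tert-butyldimethylsilyl)oxy]-3,7-dimethyl-10-(propan-2-yl)cyclodeca-3,7-dien-1-yl 2,2-dimethylpropanoate (both epimers at the sulfone carbon), via potassium sulfonyl carbanion 25 (not isolated)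
Conditions: KN(SiMe3)2 (1.1 equiv) added slowly to 24 in THF (2 mM), −78 → −20 °C
Reagents that add atoms: none
Why: KN(SiMe3)2 removes a proton from C9, the only carbon acid in reach (sulfone plus the C7=C8 bond), and carbanion 25 displaces chloride at the primary allylic carbon C10 in an intramolecular SN2 step that forms the C9–C10 bond. The closest known reaction type is the intramolecular alkylation of sulfur-stabilised allylic carbanions by allylic halides, used to close ten-membered germacrane 1,5-dienes and larger terpenoid rings. The ring closes in the 10-exo-tet mode. C9 becomes a stereocentre without control, and either epimer serves because step 17 erases it. Alkylation at C9 and not through C7 follows from the α-preference of sulfonyl allyl anions and the full substitution of C7; SN2 at C10 and not SN2' at C2 follows from the primary leaving-group carbon and the shielding of C2 by the silyloxy-bearing C3. Ring closure is favoured over intermolecular alkylation by the dilution and by the two Z alkenes, which remove four rotors and fold the chain. The pivalate has no α-hydrogen and a neopentyl-type carbonyl that the soft carbanion should not attack below 0 °C. The sulfone localises the charge at C9, so the C7=C8 geometry is kept, and C3 to C5 are not touched.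

Step 17
Reactants: 26 macrocyclic sulfone
Product: 28 (1S,3Z,7Z,9S,10R)-9-[(tert-butyldimethylsilyl)oxy]-3,7-dimethyl-10-(propan-2-yl)cyclodeca-3,7-dien-1-ol, via macrocyclic pivalate 27 (not isolated)
Conditions: PdCl2(dppp) (10 mol%), LiBHEt3 (2.5 equiv), THF, 0 °C; then LiBHEt3 (4 equiv), 0 °C → rt
Reagents that add atoms: none
Why: Palladium-catalysed reductive desulfonylation of an allylic sulfone: zerovalent palladium ionises the C9–S bond to a π-allyl complex and hydride is delivered to the less substituted terminus C9, so the C7=C8 bond stays in place. The Z geometry should hold because syn–anti exchange at C7 would need a σ-complex at that fully substituted carbon. The further hydride then cleaves the pivalate reductively and frees the C5 hydroxyl.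

Step 18
Reactants: 29 4-hydroxybenzoic acid
Product: 31 4-[(tert-butyldimethylsilyl)oxy]benzoic acid, via bis-silylated acid 30 (not isolated)
Conditions: TBSCl (2.5 equiv), imidazole, DMF, rt; then AcOH/THF/H2O, rt
Reagents that add atoms: tert-butyldimethylsilyl chloride, CC(C)(C)[Si](C)(C)Cl
Why: Silylation of phenol and acid, then selective hydrolysis of the far more labile silyl ester under mild aqueous acid, which leaves the aryl silyl ether.

Step 19
Reactants: 28 ring alcohol; 31 silyl-protected acid
Product: 33 (1S,3Z,7Z,9S,10R)-9-[(tert-butyldimethylsilyl)oxy]-3,7-dimethyl-10-(propan-2-yl)cyclodeca-3,7-dien-1-yl 4-[(tert-butyldimethylsilyl)oxy]benzoate, via mixed anhydride 32 (not isolated)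
Conditions: 31, 2,4,6-trichlorobenzoyl chloride, Et3N, THF, rt; then 28, DMAP, toluene, rt
Reagents that add atoms: none
Why: Yamaguchi esterification: DMAP transfers the aroyl group from the mixed anhydride to the hindered secondary alcohol with retention at C5 and without heating the 1,5-diene.

Step 20
Reactants: 33 bis-silyl ester
Product: 34 (1S,3Z,7Z,9S,10S)-9-hydroxy-3,7-dimethyl-10-(propan-2-yl)cyclodeca-3,7-dien-1-yl 4-hydroxybenzoate
Conditions: n-Bu4NF, AcOH (1:1), THF, 0 °C → rt
Reagents that add atoms: none
Why: Fluoride cleavage of the aryl and the secondary allylic silyl ether; the acetic acid buffer keeps the medium non-basic, so the ester should neither migrate to the freed C3 hydroxyl nor be cleaved, and the allylic alcohol sees no strong acid.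

## Compound list

1 | (Z)-3-methylpent-2-en-4-yn-1-ol | C#C/C(C)=C\CO | starting material
2 | tert-butyldimethyl{[(2Z)-3-methylpent-2-en-4-yn-1-yl]oxy}silane | C#C/C(C)=C\CO[Si](C)(C)C(C)(C)C | intermediate
3 | tert-butyldimethyl{[(2Z)-3-methylpenta-2,4-dien-1-yl]oxy}silane | C=C/C(C)=C\CO[Si](C)(C)C(C)(C)C | intermediate
4 | 9-[(3Z)-5-[(tert-butyldimethylsilyl)oxy]-3-methylpent-3-en-1-yl]-9-borabicyclo[3.3.1]nonane (not isolated) | CC(C)(C)[Si](C)(C)OC/C=C(C)\CCB1C2CCCC1CCC2 | intermediate
5 | (3Z)-5-[(tert-butyldimethylsilyl)oxy]-3-methylpent-3-en-1-ol | OCC/C(C)=C\CO[Si](C)(C)C(C)(C)C | intermediate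
6 | (3Z)-5-[(tert-butyldimethylsilyl)oxy]-3-methylpent-3-enal | O=CC/C(C)=C\CO[Si](C)(C)C(C)(C)C | intermediate
7 | (4R)-4-benzyl-3-(3-methylbutanoyl)-1,3-oxazolidin-2-one | CC(C)CC(=O)N1[C@H](Cc2ccccc2)COC1=O | starting material
8 | dibutylboron Z-enolate of 7 (not isolated) | CCCCB(CCCC)O/C(=C\C(C)C)N1[C@H](Cc2ccccc2)COC1=O | intermediate
9 | (4R)-4-benzyl-3-[(2R,3S,5Z)-7-[(tert-butyldimethylsilyl)oxy]-3-hydroxy-5-methyl-2-(propan-2-yl)hept-5-enoyl]-1,3-oxazolidin-2-one | O=C(N1[C@H](Cc2ccccc2)COC1=O)[C@H](C(C)C)[C@@H](O)C/C(C)=C\CO[Si](C)(C)C(C)(C)C | intermediate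
10 | (2R,3S,5Z)-7-[(tert-butyldimethylsilyl)oxy]-3-hydroxy-N-methoxy-N,5-dimethyl-2-(propan-2-yl)hept-5-enamide | CON(C)C(=O)[C@H](C(C)C)[C@@H](O)C/C(C)=C\CO[Si](C)(C)C(C)(C)C | intermediate
11 | propargyl alcohol | C#CCO | starting material
12 | cyclic alkenylmagnesium alkoxide, 4-methyl-2,5-dihydro-1,2-oxamagnesole (not isolated) | CC1=C[Mg]OC1 | intermediate
13 | (2Z)-3-iodo-2-methylprop-2-en-1-ol | OC/C(C)=C\I | intermediate
14 | 1-({[(2Z)-3-iodo-2-methylprop-2-en-1-yl]oxy}methyl)-4-methoxybenzene | COc1ccc(COC/C(C)=C\I)cc1 | intermediate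
15 | (Z)-3-[(4-methoxyphenyl)methoxy]-2-methylprop-1-enyllithium (not isolated) | [Li]/C=C(C)\COCc1ccc(OC)cc1 | intermediate
16 | (2Z,5R,6S,8Z)-10-[(tert-butyldimethylsilyl)oxy]-6-hydroxy-1-[(4-methoxyphenyl)methoxy]-2,8-dimethyl-5-(propan-2-yl)deca-2,8-dien-4-one | COc1ccc(COC/C(C)=C\C(=O)[C@H](C(C)C)[C@@H](O)C/C(C)=C\CO[Si](C)(C)C(C)(C)C)cc1 | intermediate
17 | (2Z,4S,5S,6S,8Z)-10-[(tert-butyldimethylsilyl)oxy]-4-hydroxy-1-[(4-methoxyphenyl)methoxy]-2,8-dimethyl-5-(propan-2-yl)deca-2,8-dien-6-yl 2,2-dimethylpropanoate | COc1ccc(COC/C(C)=C\[C@H](O)[C@H](C(C)C)[C@@H](OC(=O)C(C)(C)C)C/C(C)=C\CO[Si](C)(C)C(C)(C)C)cc1 | intermediate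
18 | (2Z,4S,5R,6S,8Z)-4,10-bis[(tert-butyldimethylsilyl)oxy]-1-[(4-methoxyphenyl)methoxy]-2,8-dimethyl-5-(propan-2-yl)deca-2,8-dien-6-yl 2,2-dimethylpropanoate | COc1ccc(COC/C(C)=C\[C@H](O[Si](C)(C)C(C)(C)C)[C@H](C(C)C)[C@@H](OC(=O)C(C)(C)C)C/C(C)=C\CO[Si](C)(C)C(C)(C)C)cc1 | intermediate
19 | (2Z,4S,5R,6S,8Z)-4-[(tert-butyldimethylsilyl)oxy]-10-hydroxy-1-[(4-methoxyphenyl)methoxy]-2,8-dimethyl-5-(propan-2-yl)deca-2,8-dien-6-yl 2,2-dimethylpropanoate | COc1ccc(COC/C(C)=C\[C@H](O[Si](C)(C)C(C)(C)C)[C@H](C(C)C)[C@@H](OC(=O)C(C)(C)C)C/C(C)=C\CO)cc1 | intermediate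
20 | C9 allylic mesylate of 19 (not isolated) | COc1ccc(COC/C(C)=C\[C@H](O[Si](C)(C)C(C)(C)C)[C@H](C(C)C)[C@@H](OC(=O)C(C)(C)C)C/C(C)=C\COS(C)(=O)=O)cc1 | intermediate
21 | (2Z,4S,5R,6S,8Z)-10-(benzenesulfonyl)-4-[(tert-butyldimethylsilyl)oxy]-1-[(4-methoxyphenyl)methoxy]-2,8-dimethyl-5-(propan-2-yl)deca-2,8-dien-6-yl 2,2-dimethylpropanoate | COc1ccc(COC/C(C)=C\[C@H](O[Si](C)(C)C(C)(C)C)[C@H](C(C)C)[C@@H](OC(=O)C(C)(C)C)C/C(C)=C\CS(=O)(=O)c2ccccc2)cc1 | intermediate
22 | (2Z,4S,5R,6S,8Z)-10-(benzenesulfonyl)-4-[(tert-butyldimethylsilyl)oxy]-1-hydroxy-2,8-dimethyl-5-(propan-2-yl)deca-2,8-dien-6-yl 2,2-dimethylpropanoate | OC/C(C)=C\[C@H](O[Si](C)(C)C(C)(C)C)[C@H](C(C)C)[C@@H](OC(=O)C(C)(C)C)C/C(C)=C\CS(=O)(=O)c1ccccc1 | intermediate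
23 | C10 allylic mesylate of 22 (not isolated) | CS(=O)(=O)OC/C(C)=C\[C@H](O[Si](C)(C)C(C)(C)C)[C@H](C(C)C)[C@@H](OC(=O)C(C)(C)C)C/C(C)=C\CS(=O)(=O)c1ccccc1 | intermediate
24 | (2Z,4S,5R,6S,8Z)-10-(benzenesulfonyl)-4-[(tert-butyldimethylsilyl)oxy]-1-chloro-2,8-dimethyl-5-(propan-2-yl)deca-2,8-dien-6-yl 2,2-dimethylpropanoate | ClC/C(C)=C\[C@H](O[Si](C)(C)C(C)(C)C)[C@H](C(C)C)[C@@H](OC(=O)C(C)(C)C)C/C(C)=C\CS(=O)(=O)c1ccccc1 | intermediate
25 | potassium α-sulfonyl allyl carbanion of 24 (not isolated) | [K+].ClC/C(C)=C\[C@H](O[Si](C)(C)C(C)(C)C)[C@H](C(C)C)[C@@H](OC(=O)C(C)(C)C)C/C(C)=C\[CH-]S(=O)(=O)c1ccccc1 | intermediate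
26 | (1S,3Z,7Z,9S,10R)-5-(benzenesulfonyl)-9-[(tert-butyldimethylsilyl)oxy]-3,7-dimethyl-10-(propan-2-yl)cyclodeca-3,7-dien-1-yl 2,2-dimethylpropanoate, both epimers at the sulfone carbon | C/C1=C/[C@H](O[Si](C)(C)C(C)(C)C)[C@H](C(C)C)[C@@H](OC(=O)C(C)(C)C)C/C(C)=C\C(S(=O)(=O)c2ccccc2)C1 | intermediate
27 | (1S,3Z,7Z,9S,10R)-9-[(tert-butyldimethylsilyl)oxy]-3,7-dimethyl-10-(propan-2-yl)cyclodeca-3,7-dien-1-yl 2,2-dimethylpropanoate (not isolated) | C/C1=C/[C@H](O[Si](C)(C)C(C)(C)C)[C@H](C(C)C)[C@@H](OC(=O)C(C)(C)C)C/C(C)=C\CC1 | intermediate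
28 | (1S,3Z,7Z,9S,10R)-9-[(tert-butyldimethylsilyl)oxy]-3,7-dimethyl-10-(propan-2-yl)cyclodeca-3,7-dien-1-ol | C/C1=C/[C@H](O[Si](C)(C)C(C)(C)C)[C@H](C(C)C)[C@@H](O)C/C(C)=C\CC1 | intermediate
29 | 4-hydroxybenzoic acid | OC(=O)c1ccc(O)cc1 | starting material
30 | tert-butyldimethylsilyl 4-[(tert-butyldimethylsilyl)oxy]benzoate (not isolated) | CC(C)(C)[Si](C)(C)OC(=O)c1ccc(O[Si](C)(C)C(C)(C)C)cc1 | intermediate
31 | 4-[(tert-butyldimethylsilyl)oxy]benzoic acid | CC(C)(C)[Si](C)(C)Oc1ccc(cc1)C(=O)O | intermediate
32 | 4-[(tert-butyldimethylsilyl)oxy]benzoic 2,4,6-trichlorobenzoic anhydride (not isolated) | CC(C)(C)[Si](C)(C)Oc1ccc(cc1)C(=O)OC(=O)c1c(Cl)cc(Cl)cc1Cl | intermediate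
33 | (1S,3Z,7Z,9S,10R)-9-[(tert-butyldimethylsilyl)oxy]-3,7-dimethyl-10-(propan-2-yl)cyclodeca-3,7-dien-1-yl 4-[(tert-butyldimethylsilyl)oxy]benzoate | C/C1=C/[C@H](O[Si](C)(C)C(C)(C)C)[C@H](C(C)C)[C@@H](OC(=O)c2ccc(O[Si](C)(C)C(C)(C)C)cc2)C/C(C)=C\CC1 | intermediate
34 | (1S,3Z,7Z,9S,10S)-9-hydroxy-3,7-dimethyl-10-(propan-2-yl)cyclodeca-3,7-dien-1-yl 4-hydroxybenzoate | C/C1=C/[C@H](O)[C@H](C(C)C)[C@@H](OC(=O)c2ccc(O)cc2)C/C(C)=C\CC1 | target

## Step count and least certain steps

Total: 20 steps. Longest linear sequence: 17 steps (1–6, 9–17, 19, 20). Steps 7–8 and step 18 are side branches.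

**Step 16 (key step).**
- What may go wrong: closure of the strained ten-membered ring may be slower than intermolecular alkylation even at 2 mM, giving dimers and oligomers. The carbanion may also attack the C5 pivalate carbonyl through a seven-membered transition state (acyl transfer to carbon). Dilution cannot cure the second.
- Fallback: remove the ester from the cyclisation substrate. Setting out from 24, i-Bu2AlH (CH2Cl2, −78 °C) cleaves the pivalate to the chloro sulfone alcohol F1. Et3SiOTf and 2,6-lutidine give the C5 triethylsilyl ether F2. KN(SiMe3)2 under the same dilution closes the ring to the macrocyclic sulfone silyl ether F3. PdCl2(dppp) and LiBHEt3 give the desulfonylated bis-silyl ether F4. PPTS in MeOH at 0 °C removes the secondary triethylsilyl group beside the hindered TBS ether and returns to the route at 28.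

**Step 10.**
- What may go wrong: hemiacetal formation and hydride transfer may be slow with the hindered aldehyde. The Lewis-acidic catalyst could then isomerise the Z enone or promote conjugate addition of the C5 hydroxyl.
- Fallback: use the small, classical aldehyde and exchange the ester afterwards. Setting out from 16, SmI2 (cat.) and acetaldehyde give the anti hydroxy acetate F5. TBSOTf and 2,6-lutidine give the silylated acetate F6. i-Bu2AlH at −78 °C frees the C5 alcohol F7. Pivaloyl chloride with DMAP in pyridine returns to the route at 18.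

**Step 17.**
- What may go wrong: hydride may be delivered to C7 instead of C9, or the π-allyl complex may undergo syn–anti isomerisation, either of which erodes the position or Z geometry of the C7=C8 bond. If ester cleavage ran ahead, the C5 alkoxide could capture the π-allyl complex.
- Fallback: change the mechanism to electron transfer and split the operation. Setting out from 26, sodium amalgam Na(Hg) with Na2HPO4 in MeOH/THF at −20 °C removes the sulfone through the allyl anion, which should protonate at the secondary carbon C9. This gives 27, isolated. i-Bu2AlH at −78 °C then cleaves the pivalate and returns to the route at 28. No new compound is needed.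

**Step 9.**
- What may go wrong: addition to the hindered amide, which carries a neighbouring alkoxide, may be incomplete. The alkoxide may fragment by retro-aldol, or the β,β-disubstituted Z enone may isomerise during work-up.
- Fallback: mask the hydroxyl before the addition. Setting out from 10, Me3SiCl and imidazole give the trimethylsilyl ether Weinreb amide F8. Alkenyllithium 15 (1.3 equiv) adds to give the silylated enone F9. Citric acid in MeOH at 0 °C removes the trimethylsilyl group and returns to the route at 16.

**Step 6.**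
- What may go wrong: the exocyclic carbonyl is shielded by the α-isopropyl group, so the aluminium amide may attack the ring carbonyl and open the oxazolidinone.
- Fallback: cleave with hydroperoxide, which is selective for the exocyclic carbonyl, and couple afterwards. Setting out from 9, LiOH and H2O2 in THF/H2O at 0 °C give the hydroxy acid F10. MeNHOMe·HCl with EDC·HCl, HOBt and i-Pr2NEt returns to the route at 10.

## Further compounds

F1 | step 16 | (2Z,4S,5R,6S,8Z)-10-(benzenesulfonyl)-4-[(tert-butyldimethylsilyl)oxy]-1-chloro-2,8-dimethyl-5-(propan-2-yl)deca-2,8-dien-6-ol | ClC/C(C)=C\[C@H](O[Si](C)(C)C(C)(C)C)[C@H](C(C)C)[C@@H](O)C/C(C)=C\CS(=O)(=O)c1ccccc1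
F2 | step 16 | C5 triethylsilyl ether of F1 | ClC/C(C)=C\[C@H](O[Si](C)(C)C(C)(C)C)[C@H](C(C)C)[C@@H](O[Si](CC)(CC)CC)C/C(C)=C\CS(=O)(=O)c1ccccc1
F3 | step 16 | ten-membered C9 phenyl sulfone with C3 TBS ether and C5 triethylsilyl ether (C9 epimers) | C/C1=C/[C@H](O[Si](C)(C)C(C)(C)C)[C@H](C(C)C)[C@@H](O[Si](CC)(CC)CC)C/C(C)=C\C(S(=O)(=O)c2ccccc2)C1
F4 | step 16 | ten-membered (Z,Z)-diene with C3 TBS ether and C5 triethylsilyl ether | C/C1=C/[C@H](O[Si](C)(C)C(C)(C)C)[C@H](C(C)C)[C@@H](O[Si](CC)(CC)CC)C/C(C)=C\CC1
F5 | step 10 | (2Z,4S,5S,6S,8Z)-10-[(tert-butyldimethylsilyl)oxy]-4-hydroxy-1-[(4-methoxyphenyl)methoxy]-2,8-dimethyl-5-(propan-2-yl)deca-2,8-dien-6-yl acetate | COc1ccc(COC/C(C)=C\[C@H](O)[C@H](C(C)C)[C@@H](OC(C)=O)C/C(C)=C\CO[Si](C)(C)C(C)(C)C)cc1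
F6 | step 10 | C3 TBS ether of F5 | COc1ccc(COC/C(C)=C\[C@H](O[Si](C)(C)C(C)(C)C)[C@H](C(C)C)[C@@H](OC(C)=O)C/C(C)=C\CO[Si](C)(C)C(C)(C)C)cc1
F7 | step 10 | (2Z,4S,5R,6S,8Z)-4,10-bis[(tert-butyldimethylsilyl)oxy]-1-[(4-methoxyphenyl)methoxy]-2,8-dimethyl-5-(propan-2-yl)deca-2,8-dien-6-ol | COc1ccc(COC/C(C)=C\[C@H](O[Si](C)(C)C(C)(C)C)[C@H](C(C)C)[C@@H](O)C/C(C)=C\CO[Si](C)(C)C(C)(C)C)cc1
F0 | step 17 | none | none
F8 | step 9 | C5 trimethylsilyl ether of Weinreb amide 10 | CON(C)C(=O)[C@H](C(C)C)[C@@H](O[Si](C)(C)C)C/C(C)=C\CO[Si](C)(C)C(C)(C)C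
F9 | step 9 | C5 trimethylsilyl ether of enone 16 | COc1ccc(COC/C(C)=C\C(=O)[C@H](C(C)C)[C@@H](O[Si](C)(C)C)C/C(C)=C\CO[Si](C)(C)C(C)(C)C)cc1
F10 | step 6 | (2R,3S,5Z)-7-[(tert-butyldimethylsilyl)oxy]-3-hydroxy-5-methyl-2-(propan-2-yl)hept-5-enoic acid | OC(=O)[C@H](C(C)C)[C@@H](O)C/C(C)=C\CO[Si](C)(C)C(C)(C)C
A1 | alternative 1 | (3Z,7Z,9S,10E)-12-bromo-9-[(tert-butyldimethylsilyl)oxy]-3,7,11-trimethyldodeca-3,7,10-trienal | O=CC/C(C)=C\CC/C(C)=C\[C@H](O[Si](C)(C)C(C)(C)C)/C=C(\C)CBr
A2 | alternative 1 | ten-membered alcohol with C5 hydroxyl, C4 isopropenyl group and C3 TBS ether | C/C1=C/[C@H](O[Si](C)(C)C(C)(C)C)[C@H](C(C)=C)[C@@H](O)C/C(C)=C\CC1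
A3 | alternative 2 | thirteen-membered cyclic allyl ether with tributylstannyl group on the oxygen-bearing C3 and PMB ether at C5 (tin-bearing carbon left open) | CCCC[Sn](CCCC)(CCCC)C1/C=C(C)\CC/C=C(C)\C[C@H](OCc2ccc(OC)cc2)/C=C(C)/CO1
A4 | alternative 2 | ten-membered alcohol with C3 hydroxyl, C4 isopropenyl group and C5 PMB ether | C/C1=C/[C@H](O)[C@H](C(C)=C)[C@@H](OCc2ccc(OC)cc2)C/C(C)=C\CC1
A5 | alternative 3 | open-chain Z-alkenyl iodide aldehyde carrying the C5 4-[(tert-butyldimethylsilyl)oxy]benzoate | O=C[C@H](C(C)C)[C@@H](OC(=O)c1ccc(O[Si](C)(C)C(C)(C)C)cc1)C/C(C)=C\CC/C(C)=C\I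
A6 | alternative 3 | O-silylated target (phenol TBS ether) | C/C1=C/[C@H](O)[C@H](C(C)C)[C@@H](OC(=O)c2ccc(O[Si](C)(C)C(C)(C)C)cc2)C/C(C)=C\CC1
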